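The data are calculated with made-up constants, and the scatter is random.

**Amounts.** Starting material and partner give target and released group, taken here as one partner per starting material. The violet flask has readings up to 72.0 h; it is looked at, and may be changed, at 4.0 d.

| flask | starting material | partner | temperature | remark | time |
|---|---|---|---|---|---|
| violet | 19 mM | 0.60 equiv | −20 °C | the very flask that is asked about, followed so far |  |
| teal | 19 mM | 0.60 equiv | −25 °C | run made earlier |  |
| flask | 19 mM | 0.600 equiv | −20 °C |  | 4.0 d |

| run | time / h | target / % | starting material / % |
|---|---|---|---|
| violet | 5.00 | 17.9 | 82.0 |
| violet | 15.0 | 33.6 | 64.7 |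
| violet | 25.0 | 38.8 | 57.8 |
| violet | 40.0 | 40.5 | 50.7 |
| violet | 60.0 | 42.2 | 47.5 |
| violet | 72.0 | 42.4 | 45.5 |
| teal | 5.00 | 10.8 | 89.6 |
| teal | 15.0 | 25.4 | 74.8 |
| teal | 25.0 | 33.0 | 65.2 |
| teal | 40.0 | 38.7 | 57.4 |
| teal | 60.0 | 40.7 | 52.0 |
| teal | 72.0 | 42.2 | 49.9 |

(readings scatter by 0.5 percentage points)

- summer: change nothing and wait 4.0 d more
- autumn: at 4.0 d raise the temperature by 10 K, then wait 4.0 d
- dawn: at 4.0 d add partner, 100 % of the amount charged, then wait 4.0 d
- midnight: at 4.0 d take out 90 % of the released group then present, then wait 4.0 d

- additions leave the volume as it is
- a reading or a percentage of target counts all its forms, free or not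

- target, in percent of the starting material first charged, at 4.0 d
- what to do for the largest gain in target; "none" if nothing gains more than 2 percentage points (summer / autumn / dawn / midnight / none)
- target present, in percent of the starting material first charged, after summer
- target present, in percent of the starting material first charged, after midnight

**The puzzle.** By 72.0 h, target plus starting material in the violet flask is 12 percentage points short of the charge, so something is taking material away. Yet from 40.0 h to 72.0 h the target reading rises by 1.9 points.

**The floor.** Partner is the limiting reagent, at 0.600 equiv. This gives a starting-material floor, the share of the charge that partner cannot consume: 40.0 %. At 72.0 h the violet flask reads 5.5 points above it, and that reserve is the starting material that partner can still consume. Over the same late stretch, starting material fell 5.2 points, and a share of 0.365 appeared as target, a rough reading given the scatter. In these violet readings the loss thus ran below the inflow. My own reckoning keeps that share over the reserve and ends near 44.4 % target once the reserve is consumed. Partner added at 4.0 d takes the total charged to 1.20 equivalents, which removes the floor, whereas the other options leave it standing.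

**The forecast.** It gives 40.5 % now, 28 % after summer and 29.5 % after midnight, and chooses dawn. It reads the drift “roughly as first-order loss of target”.

**The result.** The flask gives 42.5 % now, 43.2 % after summer and 44.6 % after midnight. The choice is dawn, with a gain of 26 points.

    starting material + partner ⇌ target + released group (K = 3.40, k = 0.0696 /M/min, Ea = 61.0 kJ/mol, ΔH = −65.0 kJ/mol)
    crystals ⇌ target, rate k2*(cs2 - [target]) while solid is left; crystals form when [target] > cs2 (solubility = 7.60 mM, k = 0.0155 /min)
    released group → by-product carried off (k = 4.13 × 10⁻⁴ /min, Ea = 78.0 kJ/mol)
    target + released group → side product (k = 0.0226 /M/min, Ea = 62.0 kJ/mol)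
    (constants at −20 °C)

**Where it parts.** At 96.0 h, c(released group) is 1.04 mM, and the half-life of dissolved target by the side-product step at that moment is 21 d, long against 4.0 d. Left for 960 h, the violet flask holds 40.0 % starting material and 0 % partner, which is the floor of 40.0 %.

**A warmer flask.** At 5 °C the charges are the same, so the floor is again 40.0 % and target can reach 60.0 % at most. That flask shows 40.0 % starting material, 0 % partner, 8.66 % side product and 51.3 % target at 96.0 h.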